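**Plan**
- The target is read as (2S)-7,4'-dihydroxyflavan-(4β→8)-epiafzelechin-(4β→8)-epiafzelechin; the upper flavan is 2,4-trans (2S,4R).
- Retrosynthesis: first the eight benzyl ethers, then both aryl bonds at C4 of the upper flavan (C4–C4a to ring A and C4–C8 to ring D), which leads back to an acyclic β-aryloxy aldehyde and a benzylated dimer; then the 4β→8 bond of the dimer; last the aryl C–O bond and the allyl C–C bond of the aldehyde.
- Enabling feature: C4 of the upper unit is a doubly benzylic methine between C4a of the resorcinol-type ring A (para to the 7-oxygen, ortho to O1) and C8 of the phloroglucinol-type ring D, so an aldehyde carbon placed there can take up both arenes in succession.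
- Forward: the aldehyde (3 steps) and the dimer (3 steps from epiafzelechin) are made separately; in the key step ring C closes by C4–C4a bond formation and the resulting flavan-4-yl cation is arylated by C8 of ring D in the same flask; hydrogenolysis finishes the route.
- Stereochemistry: upper C2 comes from a catalyst-controlled allylboration and is kept by an O-arylation that does not touch the stereocentre; upper C4 comes from C2 by axial attack on the planar cation (convergent for both C4 epimers of the intermediate); C2 and C3 of the two lower units come from the chiral pool, and the middle C4 from attack anti to the 3-OH.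

Key step: step 7

Remarks: (−)-epiafzelechin is taken as a purchasable chiral-pool compound. The sense (S)-TRIP → (S)-carbinol is assigned from the known sense (R)-catalyst → (R)-1-arylbut-3-en-1-ol; if it proves reversed, the other catalyst enantiomer is used.

**Step 1**
Reactants: 1 4-(benzyloxy)benzaldehyde
Product: 3 (S)-1-[4-(benzyloxy)phenyl]but-3-en-1-ol, via O-boryl ether 2 (not isolated)
Conditions: allylboronic acid pinacol ester (1.2 equiv), (S)-TRIP [(S)-3,3'-bis(2,4,6-triisopropylphenyl)-1,1'-binaphthyl-2,2'-diyl hydrogen phosphate, 5 mol %], toluene, −30 °C; aqueous NaHCO3 work-up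
Reagents that add atoms: allylboronic acid pinacol ester, C=CCB1OC(C)(C)C(C)(C)O1
Why: Chiral phosphoric acid-catalysed allylboration of an aryl aldehyde, in which the catalyst hydrogen-bonds to a boronate oxygen and the formyl hydrogen and the allyl group is delivered to one aldehyde face through a chair-like Zimmerman–Traxler transition state, so that the new stereocentre (the future C2 of the upper flavan) should be S, and work-up hydrolyses the O-boryl ether 2.

**Step 2**
Reactants: 3 (S)-1-[4-(benzyloxy)phenyl]but-3-en-1-ol; 4 1-(benzyloxy)-3-iodobenzene (1.5 equiv)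
Product: 5 (S)-1-(benzyloxy)-3-({1-[4-(benzyloxy)phenyl]but-3-en-1-yl}oxy)benzene
Conditions: CuI (10 mol %), 3,4,7,8-tetramethyl-1,10-phenanthroline (20 mol %), Cs2CO3 (2 equiv), toluene, 90 °C, argon
Reagents that add atoms: none
Why: Ullmann-type CuI-catalysed O-arylation of a secondary alcohol forms the aryl C–O bond (the future O1–C8a bond), so no bond at the carbinol stereocentre is broken and its S configuration is retained, while the alkene and the benzyl ethers are inert to the carbonate base.

**Step 3**
Reactants: 5 (S)-1-(benzyloxy)-3-({1-[4-(benzyloxy)phenyl]but-3-en-1-yl}oxy)benzene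
Product: 7 (S)-3-[4-(benzyloxy)phenyl]-3-[3-(benzyloxy)phenoxy]propanal, via vicinal diol 6 (not isolated)
Conditions: OsO4 (2 mol %), NaIO4 (4 equiv), 2,6-lutidine (2 equiv), dioxane/H2O 3:1, rt; used at once
Reagents that add atoms: osmium tetroxide, O=[Os](=O)(=O)=O (catalytic oxygen carrier); sodium periodate, [Na+].[O-]I(=O)(=O)=O (terminal oxidant that supplies the oxygen)
Why: Lemieux–Johnson oxidation, in which dihydroxylation of the only alkene to diol 6 and periodate cleavage in the same flask give the aldehyde one carbon shorter, with 2,6-lutidine as buffer against over-oxidation and β-elimination of the aryloxide and with the stereocentre not involved.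

**Step 4**
Reactants: 8 (−)-epiafzelechin
Product: 9 5,7,4'-tri-O-benzyl-(−)-epiafzelechin [(2R,3R)-5,7-bis(benzyloxy)-2-[4-(benzyloxy)phenyl]chroman-3-ol]
Conditions: BnBr (3.3 equiv), K2CO3 (3.5 equiv), DMF, 0 °C → rt
Reagents that add atoms: benzyl bromide, BrCc1ccccc1
Why: Williamson etherification of the three phenoxides, which K2CO3 forms selectively beside the much less acidic secondary 3-OH, at a temperature low enough that C2 is not epimerised by opening of the pyran ring.

**Step 5**
Reactants: 9 5,7,4'-tri-O-benzyl-(−)-epiafzelechin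
Product: 11 (2R,3R,4S)-5,7-bis(benzyloxy)-2-[4-(benzyloxy)phenyl]-4-(2-hydroxyethoxy)chroman-3-ol, via C4 cation hydroquinonate ion pair 10 (not isolated)
Conditions: DDQ (2 equiv), ethylene glycol (10 equiv), CH2Cl2, rt
Reagents that add atoms: ethylene glycol, OCCO
Why: Oxidative C4 functionalisation of a benzylated flavan-3-ol, in which DDQ abstracts hydride from C4 (benzylic, ortho and para to the 5- and 7-benzyloxy groups) to give the ion pair 10 of the C4 cation and the reduced quinone monoanion, and ethylene glycol adds to the planar cation on the face anti to the axial 3-OH, which should set the new C4 stereocentre as 4β (3,4-trans, 4S).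

**Step 6**
Reactants: 11 (2R,3R,4S)-5,7-bis(benzyloxy)-2-[4-(benzyloxy)phenyl]-4-(2-hydroxyethoxy)chroman-3-ol; 9 5,7,4'-tri-O-benzyl-(−)-epiafzelechin (4 equiv)
Product: 13 hexa-O-benzyl-epiafzelechin-(4β→8)-epiafzelechin, via C4 cation triflate 12 (not isolated)
Conditions: Me3SiOTf (0.2 equiv), CH2Cl2, −78 °C; aqueous NaHCO3 quench; excess 9 recovered
Reagents that add atoms: none
Why: Lewis-acid-mediated interflavan coupling (Friedel–Crafts benzylation), in which Me3SiOTf ionises the C4 glycol ether to the cation triflate 12 and C8 of 9, the free position flanked by only one benzyloxy group, attacks anti to the axial 3-OH to set the 4β (4R) stereocentre, while the fourfold excess of 9 suppresses chain extension of the product.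

**Step 7**
Reactants: 7 (S)-3-[4-(benzyloxy)phenyl]-3-[3-(benzyloxy)phenoxy]propanal (1 equiv); 13 hexa-O-benzyl-epiafzelechin-(4β→8)-epiafzelechin (2.5 equiv)
Product: 16 octa-O-benzyl-(2S)-7,4'-dihydroxyflavan-(4β→8)-epiafzelechin-(4β→8)-epiafzelechin, via 4-silyloxyflavan 14 (not isolated), via flavan-4-yl cation triflate 15 (not isolated)
Conditions: Me3SiOTf (2.2 equiv), CH2Cl2 (0.005 M in 7), −78 → −40 °C; aqueous NaHCO3 quench at −40 °C; excess 13 recovered
Reagents that add atoms: none
Why: Proposed new method: Me3SiOTf turns the aldehyde of 7 into a silyloxycarbenium ion, which is attacked by the carbon of the tethered 3-(benzyloxy)phenoxy ring that lies para to the benzyloxy group and ortho to the ether oxygen (the future C4a), a Friedel–Crafts hydroxyalkylation that is 6-exo-trig at the carbonyl, forms the C4–C4a bond, closes ring C and gives 14 as both C4 epimers. A second equivalent ionises the C4–OSiMe3 bond, so both epimers converge on the planar cation of 15, which O1 (ortho) and the 7-benzyloxy group (para) stabilise. C8 of ring D of 13 then attacks C4 to give 16; the closest known reactions are the Lewis-acid-mediated interflavan coupling of C4-oxygenated benzylated flavans with flavan nucleophiles and the twofold Friedel–Crafts condensation of an aldehyde with arenes to a diarylmethine, here made unsymmetrical by the tether. The new C4 stereocentre is controlled by C2: with the 2-aryl group equatorial on the half-chair of the cation, the nucleophile should enter axially on the face opposite to it through a chair-like transition state, which gives the 2,4-trans (4R, 4β) isomer. The order of the two arylations is secured by the high effective molarity of the six-membered closure against bimolecular attack of the hindered dimer at high dilution, the site on ring A by the para-directing benzyloxy group and the crowding of the carbon between the two oxygens, and the site on 13 by C8 of ring D being the only free position flanked by a single benzyloxy group. Excess 13 and the cold quench hold back a second alkylation and acid-induced scission or epimerisation of the interflavan bonds.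

**Step 8**
Reactants: 16 octa-O-benzyl-(2S)-7,4'-dihydroxyflavan-(4β→8)-epiafzelechin-(4β→8)-epiafzelechin
Product: 17 (2S)-7,4'-dihydroxyflavan-(4β→8)-epiafzelechin-(4β→8)-epiafzelechin (CNP0257624.1)
Conditions: H2 (1 atm), Pd(OH)2 on carbon (20 wt %), THF/MeOH/H2O 20:1:1, rt; filtration, lyophilisation
Reagents that add atoms: none
Why: Hydrogenolysis of the eight benzyl ethers over Pd(OH)2 on carbon, the standard last step for benzylated proanthocyanidins, under which the interflavan bonds, the benzylic C2–O1 bonds and all stereocentres should persist at room temperature and atmospheric pressure.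

**Compound list**
1 | 4-(benzyloxy)benzaldehyde | O=Cc1ccc(OCc2ccccc2)cc1 | starting material
2 | (S)-2-({1-[4-(benzyloxy)phenyl]but-3-en-1-yl}oxy)-4,4,5,5-tetramethyl-1,3,2-dioxaborolane | C=CC[C@H](OB1OC(C)(C)C(C)(C)O1)c1ccc(OCc2ccccc2)cc1 | intermediate (not isolated)
3 | (S)-1-[4-(benzyloxy)phenyl]but-3-en-1-ol | C=CC[C@H](O)c1ccc(OCc2ccccc2)cc1 | intermediate
4 | 1-(benzyloxy)-3-iodobenzene | Ic1cccc(OCc2ccccc2)c1 | starting material
5 | (S)-1-(benzyloxy)-3-({1-[4-(benzyloxy)phenyl]but-3-en-1-yl}oxy)benzene | C=CC[C@H](Oc1cccc(OCc2ccccc2)c1)c1ccc(OCc2ccccc2)cc1 | intermediate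
6 | (4S)-4-[4-(benzyloxy)phenyl]-4-[3-(benzyloxy)phenoxy]butane-1,2-diol (both C2 epimers) | OCC(O)C[C@H](Oc1cccc(OCc2ccccc2)c1)c1ccc(OCc2ccccc2)cc1 | intermediate (not isolated)
7 | (S)-3-[4-(benzyloxy)phenyl]-3-[3-(benzyloxy)phenoxy]propanal | O=CC[C@H](Oc1cccc(OCc2ccccc2)c1)c1ccc(OCc2ccccc2)cc1 | intermediate
8 | (−)-epiafzelechin, (2R,3R)-2-(4-hydroxyphenyl)chroman-3,5,7-triol | c1c(O)cc(O)c2c1O[C@H](c1ccc(O)cc1)[C@H](O)C2 | starting material
9 | 5,7,4'-tri-O-benzyl-(−)-epiafzelechin, (2R,3R)-5,7-bis(benzyloxy)-2-[4-(benzyloxy)phenyl]chroman-3-ol | c1c(OCc2ccccc2)cc(OCc2ccccc2)c2c1O[C@H](c1ccc(OCc3ccccc3)cc1)[C@H](O)C2 | intermediate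
10 | (2R,3R)-5,7-bis(benzyloxy)-2-[4-(benzyloxy)phenyl]-3-hydroxychroman-4-ylium 2,3-dichloro-5,6-dicyano-4-hydroxyphenolate (ion pair) | c1c(OCc2ccccc2)cc(OCc2ccccc2)c2c1O[C@H](c1ccc(OCc3ccccc3)cc1)[C@H](O)[CH+]2.[O-]c1c(Cl)c(Cl)c(O)c(C#N)c1C#N | intermediate (not isolated)
11 | (2R,3R,4S)-5,7-bis(benzyloxy)-2-[4-(benzyloxy)phenyl]-4-(2-hydroxyethoxy)chroman-3-ol (4β-glycol ether) | c1c(OCc2ccccc2)cc(OCc2ccccc2)c2c1O[C@H](c1ccc(OCc3ccccc3)cc1)[C@H](O)[C@H]2OCCO | intermediate
12 | (2R,3R)-5,7-bis(benzyloxy)-2-[4-(benzyloxy)phenyl]-3-hydroxychroman-4-ylium trifluoromethanesulfonate (ion pair) | c1c(OCc2ccccc2)cc(OCc2ccccc2)c2c1O[C@H](c1ccc(OCc3ccccc3)cc1)[C@H](O)[CH+]2.[O-]S(=O)(=O)C(F)(F)F | intermediate (not isolated)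
13 | hexa-O-benzyl-epiafzelechin-(4β→8)-epiafzelechin; upper unit (2R,3R,4R), lower unit (2R,3R), both 3-OH free | c1c(OCc2ccccc2)cc(OCc2ccccc2)c2c1O[C@H](c1ccc(OCc3ccccc3)cc1)[C@H](O)[C@H]2c1c(OCc2ccccc2)cc(OCc2ccccc2)c2c1O[C@H](c1ccc(OCc3ccccc3)cc1)[C@H](O)C2 | intermediate
14 | (2S)-7-(benzyloxy)-2-[4-(benzyloxy)phenyl]-4-[(trimethylsilyl)oxy]chroman (both C4 epimers) | C[Si](C)(C)OC1C[C@@H](c2ccc(OCc3ccccc3)cc2)Oc2cc(OCc3ccccc3)ccc21 | intermediate (not isolated)
15 | (2S)-7-(benzyloxy)-2-[4-(benzyloxy)phenyl]chroman-4-ylium trifluoromethanesulfonate (ion pair) | [CH+]1C[C@@H](c2ccc(OCc3ccccc3)cc2)Oc2cc(OCc3ccccc3)ccc21.[O-]S(=O)(=O)C(F)(F)F | intermediate (not isolated)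
16 | octa-O-benzyl-(2S)-7,4'-dihydroxyflavan-(4β→8)-epiafzelechin-(4β→8)-epiafzelechin; upper unit (2S,4R), middle unit (2R,3R,4S), lower unit (2R,3R) | c5ccccc5COc1ccc([C@@H]2C[C@@H](c3c(OCc5ccccc5)cc(OCc5ccccc5)c4c3O[C@H](c3ccc(OCc5ccccc5)cc3)[C@H](O)[C@H]4c3c(OCc5ccccc5)cc(OCc5ccccc5)c4c3O[C@H](c3ccc(OCc5ccccc5)cc3)[C@H](O)C4)c3ccc(OCc5ccccc5)cc3O2)cc1 | intermediate
17 | (2S)-7,4'-dihydroxyflavan-(4β→8)-epiafzelechin-(4β→8)-epiafzelechin (CNP0257624.1) | Oc1ccc([C@@H]2C[C@@H](c3c(O)cc(O)c4c3O[C@H](c3ccc(O)cc3)[C@H](O)[C@H]4c3c(O)cc(O)c4c3O[C@H](c3ccc(O)cc3)[C@H](O)C4)c3ccc(O)cc3O2)cc1 | target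

**Totals**
Total step count: 8. Longest linear sequence: 5 steps (steps 4, 5, 6, 7, 8 from 8; equally steps 1, 2, 3, 7, 8 from 1).

**Steps most likely to fail**

Step 7. Several processes may intervene:
- loss of the aryloxide from the activated aldehyde by β-elimination before ring closure;
- attack of the dimer on the aldehyde ahead of ring closure, which would pass through a different cation and could change the stereochemical course;
- poor facial selectivity in the arylation of the cation;
- a second alkylation of the product.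

The fallback uses known chemistry, sets out from 7 and returns at 16. Pinnick oxidation (NaClO2, NaH2PO4, 2-methylbut-2-ene, t-BuOH/H2O) would give (S)-3-[4-(benzyloxy)phenyl]-3-[3-(benzyloxy)phenoxy]propanoic acid F1. Intramolecular Friedel–Crafts acylation ((CF3CO)2O, CH2Cl2, 0 °C) would close ring C at the ketone level to (S)-7-(benzyloxy)-2-[4-(benzyloxy)phenyl]chroman-4-one F2. NaBH4 (MeOH/THF, 0 °C) would give the 2,4-cis alcohol (2S,4S)-7-(benzyloxy)-2-[4-(benzyloxy)phenyl]chroman-4-ol F3, an isolable electrophile. F3 and excess 13 with catalytic Me3SiOTf (CH2Cl2, −78 °C), the established coupling of a C4-hydroxylated flavan with a flavan nucleophile, would then give 16 through the cation of 15. This removes the first two failure modes; it does not change the facial selectivity, so any 4α epimer would be separated by chromatography.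

Step 2. The hindered secondary benzylic alkoxide may couple slowly, with competing oxidation of the carbinol or reduction of the aryl iodide. The fallback sets out from 1 and returns at 5. Allylboration of 1 with (R)-TRIP would give (R)-1-[4-(benzyloxy)phenyl]but-3-en-1-ol F4. A Mitsunobu reaction with 3-(benzyloxy)phenol (PPh3, diisopropyl azodicarboxylate, toluene, −20 → 0 °C) would then form the benzylic C–O bond with inversion to give 5. The bond is thus made at the stereocentre instead of at the arene.

Step 3. The β-aryloxy aldehyde may lose the aryloxide by β-elimination (retro-oxa-Michael) or be over-oxidised during cleavage, isolation or storage. The fallback sets out from 5 and returns at 7. After the OsO4/NaIO4 cleavage, NaBH4 added to the same flask would reduce the aldehyde as it is formed to (S)-3-[4-(benzyloxy)phenyl]-3-[3-(benzyloxy)phenoxy]propan-1-ol F5, which can be purified and stored. Dess–Martin periodinane (CH2Cl2, rt) immediately before step 7 would give 7 under anhydrous, non-basic conditions, and its filtered solution would be used directly.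

**Further compounds**
F1 | step 7 | (S)-3-[4-(benzyloxy)phenyl]-3-[3-(benzyloxy)phenoxy]propanoic acid | OC(=O)C[C@H](Oc1cccc(OCc2ccccc2)c1)c1ccc(OCc2ccccc2)cc1
F2 | step 7 | (S)-7-(benzyloxy)-2-[4-(benzyloxy)phenyl]chroman-4-one | O=C1C[C@@H](c2ccc(OCc3ccccc3)cc2)Oc2cc(OCc3ccccc3)ccc21
F3 | step 7 | (2S,4S)-7-(benzyloxy)-2-[4-(benzyloxy)phenyl]chroman-4-ol | O[C@H]1C[C@@H](c2ccc(OCc3ccccc3)cc2)Oc2cc(OCc3ccccc3)ccc21
F4 | step 2 | (R)-1-[4-(benzyloxy)phenyl]but-3-en-1-ol | C=CC[C@@H](O)c1ccc(OCc2ccccc2)cc1
F5 | step 3 | (S)-3-[4-(benzyloxy)phenyl]-3-[3-(benzyloxy)phenoxy]propan-1-ol | OCC[C@H](Oc1cccc(OCc2ccccc2)c1)c1ccc(OCc2ccccc2)cc1
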